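## Retrosynthetic overview

1. The last step is removal of three methoxymethyl (MOM) ethers from the (2S)-tri-MOM flavanone; no bond to the stereocentre is touched after it is made.
2. Key disconnection C2–C1′ (ring C to ring B): the protected flavanone comes from a 6,8-diprenyl-7-(MOM-oxy)chromone and 2,4-bis(MOM-oxy)bromobenzene. Chromone C2, normally the electrophilic β-carbon, is converted in situ into a nickel-bound homoenolate (a 4-silyloxy-2H-chromen-2-yl nickel species) and joined to the electrophilic carbon of the aryl bromide under a chiral ligand, which sets (2S).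
3. The chromone comes from the 2-hydroxyacetophenone and a one-carbon unit (enaminone, then ring closure with loss of dimethylamine).
4. The two prenyl C–C bonds come from double C-prenylation of 2,4-dihydroxyacetophenone; the aryl bromide comes from 4-bromoresorcinol.
5. Ring order: ring A is bought, ring C (pyranone) is closed in step 3, ring B (bought) is attached in step 5.

Assumption: the facial sense of the nickel-catalysed key step cannot be predicted with certainty. The route is written with (S,S)-i-Pr-BiOX; if the first analytical run (chiral HPLC) shows the (2R) product, the equally available (R,R) ligand is used instead.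

Abbreviations: prenyl = 3-methylbut-2-en-1-yl; MOM = methoxymethyl; BiOX = 4,4′-disubstituted 4,4′,5,5′-tetrahydro-2,2′-bioxazole.

## Route

Step 1
Reactants: 1 2,4-dihydroxyacetophenone; 2 prenyl bromide (1-bromo-3-methylbut-2-ene, 2.4 equiv)
Product: 3 1-[2,4-dihydroxy-3,5-bis(3-methylbut-2-en-1-yl)phenyl]ethan-1-one
Conditions: KOH (10% aq), 0 °C → rt
Reagents that add atoms: none
Why: Double C-alkylation of the ambident phenoxide (aqueous hydroxide favours C- over O-attack); C3 and C5 are the only ring positions ortho/para to both oxygens, so the di-C-prenyl product is necessarily the 3,5-isomer, separated by chromatography from mono-prenylated material that is recycled.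

Step 2
Reactants: 3 1-[2,4-dihydroxy-3,5-bis(3-methylbut-2-en-1-yl)phenyl]ethan-1-one
Product: 4 1-[2-hydroxy-4-(methoxymethoxy)-3,5-bis(3-methylbut-2-en-1-yl)phenyl]ethan-1-one
Conditions: MeOCH2Cl (1.2 equiv), K2CO3, acetone, rt
Reagents that add atoms: chloromethyl methyl ether, COCCl
Why: Williamson-type O-alkylation; the 2-OH is locked in a hydrogen bond to the acetyl group, so the weak base ionises and alkylates only the 4-OH.

Step 3
Reactants: 4 1-[2-hydroxy-4-(methoxymethoxy)-3,5-bis(3-methylbut-2-en-1-yl)phenyl]ethan-1-one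
Product: 6 7-(methoxymethoxy)-6,8-bis(3-methylbut-2-en-1-yl)-4H-chromen-4-one, via enaminone 5 (not isolated)
Conditions: Me2NCH(OMe)2, toluene, 95 °C; then AcOH, 60 °C
Reagents that add atoms: N,N-dimethylformamide dimethyl acetal, COC(OC)N(C)C
Why: Enaminone chromone synthesis: condensation at the acetyl CH3, then acid-promoted intramolecular oxa-Michael addition and loss of dimethylamine closes ring C, and acetic acid is too weak to cleave the MOM ether or cyclise the prenyl groups.

Step 4
Reactants: 7 4-bromobenzene-1,3-diol (4-bromoresorcinol)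
Product: 8 1-bromo-2,4-bis(methoxymethoxy)benzene
Conditions: MeOCH2Cl (2.5 equiv), K2CO3, acetone, reflux
Reagents that add atoms: chloromethyl methyl ether, COCCl
Why: Plain double Williamson-type O-alkylation of a resorcinol.

Step 5
Reactants: 6 7-(methoxymethoxy)-6,8-bis(3-methylbut-2-en-1-yl)-4H-chromen-4-one; 8 1-bromo-2,4-bis(methoxymethoxy)benzene
Product: 10 (2S)-2-[2,4-bis(methoxymethoxy)phenyl]-7-(methoxymethoxy)-6,8-bis(3-methylbut-2-en-1-yl)-2,3-dihydro-4H-chromen-4-one, via triethylsilyl enol ether 9 (not isolated)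
Conditions: NiCl2(MeOCH2CH2OMe) (10 mol %), (S,S)-i-Pr-BiOX (12 mol %), Mn powder (2.5 equiv), Et3SiCl (1.5 equiv), DMF, 30 °C; then 1 M HCl, THF, 0 °C
Reagents that add atoms: none
Why: Proposed new method: nickel-catalysed enantioselective reductive conjugate arylation, in which zerovalent nickel (formed by Mn) and Et3SiCl convert chromone 6 into a 4-silyloxy-2H-chromen-2-yl (silyloxyallyl) nickel species, a homoenolate whose C2 is now nucleophilic, and this couples with the electrophilic bromide carbon of 8 by C–C reductive elimination inside the C2-symmetric BiOX pocket, which fixes C2 as (S), while the product is held as silyl enol ether 9 until cold dilute acid protonates C3 only; the closest known reaction type is the racemic nickel/neocuproine/Mn/R3SiCl reductive conjugate arylation of enones through silyloxyallylnickel intermediates, together with nickel-catalysed enantioselective reductive arylations of enones by aryl halides.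

Step 6
Reactants: 10 (2S)-2-[2,4-bis(methoxymethoxy)phenyl]-7-(methoxymethoxy)-6,8-bis(3-methylbut-2-en-1-yl)-2,3-dihydro-4H-chromen-4-one
Product: 11 (2S)-2-(2,4-dihydroxyphenyl)-7-hydroxy-6,8-bis(3-methylbut-2-en-1-yl)-2,3-dihydro-4H-chromen-4-one
Conditions: 3 M HCl (aq), MeOH, 40 °C
Reagents that add atoms: none
Why: Acid-catalysed transacetalisation to methanol removes all three MOM groups (the usual end-game for prenylated flavonoids); no base is present, so the flavanone cannot open to the chalcone and C2 stays (S), and mild temperature with short reaction time keeps the prenyl groups from cyclising onto the 7-OH.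

## Compound list

1 | 2,4-dihydroxyacetophenone | CC(=O)c1ccc(O)cc1O | starting material
2 | prenyl bromide (1-bromo-3-methylbut-2-ene) | CC(C)=CCBr | starting material
3 | 1-[2,4-dihydroxy-3,5-bis(3-methylbut-2-en-1-yl)phenyl]ethan-1-one | CC(=O)c1cc(CC=C(C)C)c(O)c(CC=C(C)C)c1O | intermediate
4 | 1-[2-hydroxy-4-(methoxymethoxy)-3,5-bis(3-methylbut-2-en-1-yl)phenyl]ethan-1-one | CC(=O)c1cc(CC=C(C)C)c(OCOC)c(CC=C(C)C)c1O | intermediate
5 | (2E)-3-(dimethylamino)-1-[2-hydroxy-4-(methoxymethoxy)-3,5-bis(3-methylbut-2-en-1-yl)phenyl]prop-2-en-1-one | CN(C)/C=C/C(=O)c1cc(CC=C(C)C)c(OCOC)c(CC=C(C)C)c1O | intermediate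
6 | 7-(methoxymethoxy)-6,8-bis(3-methylbut-2-en-1-yl)-4H-chromen-4-one | O=c1ccoc2c(CC=C(C)C)c(OCOC)c(CC=C(C)C)cc12 | intermediate
7 | 4-bromobenzene-1,3-diol | Oc1ccc(Br)c(O)c1 | starting material
8 | 1-bromo-2,4-bis(methoxymethoxy)benzene | COCOc1ccc(Br)c(OCOC)c1 | intermediate
9 | {[(2S)-2-[2,4-bis(methoxymethoxy)phenyl]-7-(methoxymethoxy)-6,8-bis(3-methylbut-2-en-1-yl)-2H-chromen-4-yl]oxy}triethylsilane | CC(C)=CCc1cc2c(c(CC=C(C)C)c1OCOC)O[C@H](c1ccc(OCOC)cc1OCOC)C=C2O[Si](CC)(CC)CC | intermediate
10 | (2S)-2-[2,4-bis(methoxymethoxy)phenyl]-7-(methoxymethoxy)-6,8-bis(3-methylbut-2-en-1-yl)-2,3-dihydro-4H-chromen-4-one | CC(C)=CCc1cc2c(c(CC=C(C)C)c1OCOC)O[C@H](c1ccc(OCOC)cc1OCOC)CC2=O | intermediate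
11 | (2S)-2-(2,4-dihydroxyphenyl)-7-hydroxy-6,8-bis(3-methylbut-2-en-1-yl)-2,3-dihydro-4H-chromen-4-one | CC(C)=CCc1cc2c(c(CC=C(C)C)c1O)O[C@H](c1ccc(O)cc1O)CC2=O | target

## Step count and risks

Total steps: 6. Longest linear sequence: 5 (steps 1, 2, 3, 5, 6); step 4 is a one-step side branch.

**Step 5 (most likely to fail).** The chromone is a vinylogous ester and may enter the nickel cycle slowly. Homocoupling of either partner can compete, and the ee or even the sense of induction is unproven. The reductive, two-electrophile polarity is kept because it avoids a 2,4-dioxygenated arylboronic acid, which protodeboronates readily. The fallback sets out from 6 and 8 and returns at 10. The coupling is run with the achiral ligand neocuproine (2,9-dimethyl-1,10-phenanthroline), NiCl2(MeOCH2CH2OMe), Mn and Et3SiCl in DMF, the ligand used in the racemic precedent for this reaction type. This gives the racemic triethylsilyl enol ether F1, hydrolysed with cold dilute HCl to the racemic tri-MOM flavanone F2. A kinetic resolution by asymmetric transfer hydrogenation follows, with RuCl[(R,R)-TsDPEN](p-cymene) and HCO2H/Et3N. The (2R) ketone is reduced faster to the cis-(2R,4R)-flavan-4-ol F3, which is removed by chromatography. The unreacted ketone is 10, at most 50% of the material.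

**Step 1.** The double C-prenylation gives mixtures of O-alkyl, mono-C-alkyl and geminally dialkylated products, so the yield of 3 is expected to be only about 20–30%. The fallback sets out from 1 and returns at 3. Both activated positions are iodinated with I2/HIO3 in aqueous ethanol to give 1-(2,4-dihydroxy-3,5-diiodophenyl)ethan-1-one F4. A two-fold Stille coupling with tributyl(3-methylbut-2-en-1-yl)stannane and Pd(PPh3)4 in DMF at 90 °C then installs both prenyl groups at positions fixed by the halogens.

**Step 6.** Brønsted acid can cyclise a prenyl group onto the freed 7-OH (giving a dimethylchroman) and can erode the ee of a 2′,4′-dihydroxyflavanone on prolonged exposure. The fallback sets out from 10 and returns at 11. Et3SiOTf with 2,2′-bipyridyl in CH2Cl2 at 0 °C exchanges the three aryl MOM acetals for aryl triethylsilyl ethers without free acid, giving the (2S)-tris(triethylsilyl) ether F5. Et3N·3HF in THF at 0 °C then removes the silyl groups under weakly acidic, non-basic conditions.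

## Further compounds

F1 | step 5 | racemic {[2-[2,4-bis(methoxymethoxy)phenyl]-7-(methoxymethoxy)-6,8-bis(3-methylbut-2-en-1-yl)-2H-chromen-4-yl]oxy}triethylsilane | CC(C)=CCc1cc2c(c(CC=C(C)C)c1OCOC)OC(c1ccc(OCOC)cc1OCOC)C=C2O[Si](CC)(CC)CC
F2 | step 5 | racemic 2-[2,4-bis(methoxymethoxy)phenyl]-7-(methoxymethoxy)-6,8-bis(3-methylbut-2-en-1-yl)-2,3-dihydro-4H-chromen-4-one | CC(C)=CCc1cc2c(c(CC=C(C)C)c1OCOC)OC(c1ccc(OCOC)cc1OCOC)CC2=O
F3 | step 5 | (2R,4R)-2-[2,4-bis(methoxymethoxy)phenyl]-7-(methoxymethoxy)-6,8-bis(3-methylbut-2-en-1-yl)-3,4-dihydro-2H-chromen-4-ol | CC(C)=CCc1cc2c(c(CC=C(C)C)c1OCOC)O[C@@H](c1ccc(OCOC)cc1OCOC)C[C@H]2O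
F4 | step 1 | 1-(2,4-dihydroxy-3,5-diiodophenyl)ethan-1-one | CC(=O)c1cc(I)c(O)c(I)c1O
F5 | step 6 | (2S)-2-[2,4-bis(triethylsilyloxy)phenyl]-7-(triethylsilyloxy)-6,8-bis(3-methylbut-2-en-1-yl)-2,3-dihydro-4H-chromen-4-one | CC(C)=CCc1cc2c(c(CC=C(C)C)c1O[Si](CC)(CC)CC)O[C@H](c1ccc(O[Si](CC)(CC)CC)cc1O[Si](CC)(CC)CC)CC2=O
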